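**Retrosynthetic overview**
- The spiro-dihydrofuranol is cut at C(spiro)–CH(OH) and at O–C4 of the pyranone: enolate O-hetarylation plus intramolecular allylboration joins a β-boryl decalone to 4-chloro-3-formyl-6-(pyridin-3-yl)-2-pyranone, which is made separately and attached last.
- The β-boryl decalone comes from the spiro-lactone enone by conjugate borylation; the δ-lactone comes from a formyl ester by reduction and lactonisation.
- Ring A is closed by a photochemical dehydrogenative enol ether–olefin cyclisation that forms the bond between the isopropenyl-bearing CH and the quaternary lactone carbon (key step).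
- The cyclisation substrate comes from (S)-carvone: allylic oxidation to the 2-substituted acrolein, hetero-Diels–Alder reaction with ketene diethyl acetal (masked lactone), then methylation and homoprenylation next to the ketone.
- Ring order: ring B (bought as carvone), dihydropyran (masked lactone), ring A, δ-lactone, pyranone (separate branch), spiro-dihydrofuran.

Assumption: decalin positions in the names use naphthalen-1-one locants (C1 = ring-B carbonyl, later the furan spiro carbon; C4a/C8a = ring fusion; C5 = lactone spiro carbon; C6 = isopropenyl-bearing carbon); the route is a paper design and no step has been run.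

**Step 1**
Reactants: 1 (S)-(+)-carvone
Product: 3 10-oxocarvone (2-[(1S)-4-methyl-5-oxocyclohex-3-en-1-yl]prop-2-enal), via 10-hydroxycarvone 2 (not isolated)
Conditions: SeO2 (10 mol%), t-BuOOH, CH2Cl2, rt; then MnO2, CH2Cl2, rt
Reagents that add atoms: tert-butyl hydroperoxide CC(C)(C)OO
Why: Selenium dioxide ene/[2,3]-sigmatropic allylic oxidation takes the isopropenyl CH3 (preferred over the ring CH; the enone γ-CH2 is deactivated) and MnO2 oxidises the allylic alcohol to the enal, leaving the bought stereocentre untouched.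

**Step 2**
Reactants: 3 10-oxocarvone + 4 1,1-diethoxyethene
Product: 5 (5S)-5-(2,2-diethoxy-3,4-dihydro-2H-pyran-5-yl)-2-methylcyclohex-2-en-1-one
Conditions: 4 (2 equiv), PhMe, 50 °C; basic alumina
Reagents that add atoms: none
Why: Inverse-demand hetero-Diels–Alder reaction of the 2-substituted acrolein (1-oxadiene) with the ketene acetal, much faster than any reaction at the hindered ring enone, installs the future lactone C–C–C(=O) unit and masks the aldehyde as a base-stable cyclic enol ether without creating a stereocentre.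

**Step 3**
Reactants: 5 dihydropyranyl enone
Product: 6 (5S)-5-(2,2-diethoxy-3,4-dihydro-2H-pyran-5-yl)-2,6-dimethylcyclohex-2-en-1-one (both C6 epimers)
Conditions: LiN(iPr)2, THF, −78 °C; MeI
Reagents that add atoms: iodomethane CI
Why: Kinetic α′-enolate methylation as with carvone itself; the new stereocentre is erased by re-enolisation in step 4, so its configuration does not matter.

**Step 4**
Reactants: 6 methylated enone + 7 5-bromo-2-methylpent-2-ene
Product: 8 (5R,6R)-5-(2,2-diethoxy-3,4-dihydro-2H-pyran-5-yl)-2,6-dimethyl-6-(4-methylpent-3-en-1-yl)cyclohex-2-en-1-one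
Conditions: LiN(iPr)2, THF/DMPU, −78 °C; 7, n-Bu4NI (cat.), −78 to 0 °C
Reagents that add atoms: none
Why: Enolate C-alkylation in which the electrophile enters anti to the neighbouring dihydropyranyl group (as in alkylations of 6-methylcarvone), so the chain is trans and the methyl cis to that group, which fixes the quaternary angular-methyl carbon.

**Step 5**
Reactants: 8 cyclisation substrate
Product: 10 ethyl 3-[5-formyl-2,8a-dimethyl-1-oxo-6-(prop-1-en-2-yl)-1,4,4a,5,6,7,8,8a-octahydronaphthalen-5-yl]propanoate (4a-H trans to 8a-CH3; 5-CHO cis to 8a-CH3; 6-isopropenyl cis to 5-CHO), via spiro lactol orthoester 9 (not isolated)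
Conditions: 9-mesityl-10-methylacridinium perchlorate (5 mol%), Co(dmgH)2(py)Cl (5 mol%), 2,6-lutidine, H2O (5 equiv), MeCN, 450 nm LEDs, rt, Ar; then SiO2
Reagents that add atoms: water O
Why: Proposed new method: a photoredox/cobaloxime dual-catalytic dehydrogenative enol ether–olefin cyclisation in which the excited acridinium oxidises the cyclic enol ether to its radical cation, the tethered trisubstituted alkene attacks the enol-ether β-carbon through a chair 6-exo transition state that forms ring A trans-fused with the small vinylic CH (not the ring CH2) of the dihydropyran next to the angular-methyl carbon (minimised allylic 1,3-strain, so the future lactone OCH2 carbon ends axial and cis to the angular CH3 and the isopropenyl carbon equatorial), water traps the oxocarbenium ion, and divalent cobalt abstracts a methyl hydrogen from the tertiary radical to give the isopropenyl group with release of H2; the closest known reaction types are anodic enol ether–olefin coupling and acridinium/cobaloxime dehydrogenative alkene functionalisation.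

**Step 6**
Reactants: 10 aldehyde ester
Product: 12 spiro-lactone enone (tetrahydro-2H-pyran-2-one spiro-fused at C5 of 2,8a-dimethyl-6-(prop-1-en-2-yl)-4a,5,6,7,8,8a-hexahydronaphthalen-1(4H)-one; lactone OCH2 cis to 8a-CH3), via hydroxy ester 11 (not isolated)
Conditions: NaBH4, MeOH/CH2Cl2, −40 °C; then PPTS (cat.), PhMe, 60 °C
Reagents that add atoms: none
Why: Chemoselective borohydride reduction of the aldehyde in the presence of the hindered conjugated ketone and the ester, followed by acid-catalysed δ-lactonisation; no stereocentre is touched.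

**Step 7**
Reactants: 12 spiro-lactone enone
Product: 13 β-boryl ketone (3-(4,4,5,5-tetramethyl-1,3,2-dioxaborolan-2-yl) saturated ketone of 12; boron cis to 4a-H; C2 epimers)
Conditions: CuCl (5 mol%), NaOtBu (10 mol%), DPEphos (5 mol%), B2pin2, i-PrOH (2 equiv), THF, rt
Reagents that add atoms: bis(pinacolato)diboron CC1(C)OB(OC1(C)C)B1OC(C)(C)C(C)(C)O1
Why: Copper-catalysed conjugate borylation of the enone, where the boryl group adds axially and trans to the ring-A bond on the ring-fusion CH (the carvone rule), placing boron on the face from which the carbinol carbon must later be delivered.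

**Step 8**
Reactants: 14 nicotinoyl chloride hydrochloride + 15 2,2,6-trimethyl-4H-1,3-dioxin-4-one
Product: 17 4-hydroxy-6-(pyridin-3-yl)-2H-pyran-2-one, via acyl dioxinone 16 (not isolated)
Conditions: LiN(SiMe3)2 (3.1 equiv), THF, −78 °C; then PhMe, reflux
Reagents that add atoms: none
Why: γ-Acylation of the dioxinone dienolate followed by dioxinone thermolysis (loss of acetone to an acylketene) and ring closure through the enolised ketone oxygen gives the 4-hydroxy-2-pyranone.

**Step 9**
Reactants: 17 4-hydroxy-6-(pyridin-3-yl)-2H-pyran-2-one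
Product: 18 4-chloro-2-oxo-6-(pyridin-3-yl)-2H-pyran-3-carbaldehyde
Conditions: POCl3, DMF, 0 to 60 °C; aq. NaOAc
Reagents that add atoms: N,N-dimethylformamide CN(C)C=O; phosphoryl chloride O=P(Cl)(Cl)Cl; water O
Why: Vilsmeier–Haack formylation at C3 with concomitant conversion of the 4-OH into chloride, as established for 4-hydroxycoumarin and 4-hydroxy-6-methyl-2-pyranone.

**Step 10**
Reactants: 13 β-boryl ketone + 18 4-chloro-2-oxo-6-(pyridin-3-yl)-2H-pyran-3-carbaldehyde
Product: 22 target CNP0126103.3 (furan O cis to 8a-CH3; carbinol OH cis to the methyl-bearing alkene carbon across the dihydrofuran), via potassium enolate 19 (not isolated), via allylboronate aldehyde 20 (not isolated), via pinacol borate ester 21 (not isolated)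
Conditions: KN(SiMe3)2 (1.0 equiv), THF, −78 to −20 °C; 18, 18-crown-6, −78 to 45 °C; aq. NH4Cl
Reagents that add atoms: none
Why: The only enolisable ketone position gives a potassium enolate that is O-hetarylated by addition–elimination on the vinylogous acid chloride, and the resulting γ-oxygenated allylboronate allylborates the neighbouring aldehyde through a closed six-membered (Zimmerman–Traxler type) transition state, so the carbinol carbon is delivered to the furan spiro carbon on the boron-bearing face (opposite the axial angular methyl) and the B–O bridge places the OH cis to the regenerated ring-B alkene carbon.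

**Compound list**
1 | (S)-(+)-carvone, (5S)-2-methyl-5-(prop-1-en-2-yl)cyclohex-2-en-1-one | CC1=CC[C@@H](CC1=O)C(C)=C | starting material
2 | 10-hydroxycarvone, (5S)-5-(3-hydroxyprop-1-en-2-yl)-2-methylcyclohex-2-en-1-one | CC1=CC[C@@H](CC1=O)C(=C)CO | intermediate
3 | 10-oxocarvone, 2-[(1S)-4-methyl-5-oxocyclohex-3-en-1-yl]prop-2-enal | CC1=CC[C@@H](CC1=O)C(=C)C=O | intermediate
4 | 1,1-diethoxyethene (ketene diethyl acetal) | C=C(OCC)OCC | starting material
5 | (5S)-5-(2,2-diethoxy-3,4-dihydro-2H-pyran-5-yl)-2-methylcyclohex-2-en-1-one | CC1=CC[C@@H](CC1=O)C1=COC(OCC)(OCC)CC1 | intermediate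
6 | (5S)-5-(2,2-diethoxy-3,4-dihydro-2H-pyran-5-yl)-2,6-dimethylcyclohex-2-en-1-one, C6 epimers | CC1=CC[C@@H](C(C)C1=O)C1=COC(OCC)(OCC)CC1 | intermediate
7 | 5-bromo-2-methylpent-2-ene | CC(C)=CCCBr | starting material
8 | (5R,6R)-5-(2,2-diethoxy-3,4-dihydro-2H-pyran-5-yl)-2,6-dimethyl-6-(4-methylpent-3-en-1-yl)cyclohex-2-en-1-one (side chain trans to the dihydropyranyl group) | CC1=CC[C@@H]([C@@](C)(CCC=C(C)C)C1=O)C1=COC(OCC)(OCC)CC1 | intermediate
9 | spiro lactol orthoester: 6,6-diethoxytetrahydropyran-2-ol spiro-fused through its C3 at C5 of the decalin of 10 (lactol carbon epimers) | C=C(C)[C@@H]1CC[C@]2(C)[C@H](CC=C(C)C2=O)[C@@]12CCC(OCC)(OCC)OC2O | intermediate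
10 | ethyl 3-[5-formyl-2,8a-dimethyl-1-oxo-6-(prop-1-en-2-yl)-1,4,4a,5,6,7,8,8a-octahydronaphthalen-5-yl]propanoate; 4a-H trans to 8a-CH3, 5-CHO cis to 8a-CH3, 6-isopropenyl cis to 5-CHO, C4a as C5 of (S)-carvone | C=C(C)[C@@H]1CC[C@]2(C)[C@H](CC=C(C)C2=O)[C@@]1(C=O)CCC(=O)OCC | intermediate
11 | hydroxy ester: 10 with the 5-CHO reduced to 5-CH2OH | C=C(C)[C@@H]1CC[C@]2(C)[C@H](CC=C(C)C2=O)[C@@]1(CO)CCC(=O)OCC | intermediate
12 | spiro-lactone enone: tetrahydro-2H-pyran-2-one spiro-fused (its C5) at C5 of 2,8a-dimethyl-6-(prop-1-en-2-yl)-4a,5,6,7,8,8a-hexahydronaphthalen-1(4H)-one; lactone OCH2 cis to 8a-CH3, 6-isopropenyl cis to that OCH2, trans ring fusion | C=C(C)[C@@H]1CC[C@]2(C)[C@H](CC=C(C)C2=O)[C@@]12CCC(=O)OC2 | intermediate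
13 | β-boryl ketone: 2,3-dihydro-12 bearing a pinacolboryl group at C3, cis to 4a-H; C2 epimers | C=C(C)[C@@H]1CC[C@]2(C)[C@H](C[C@H](B3OC(C)(C)C(C)(C)O3)C(C)C2=O)[C@@]12CCC(=O)OC2 | intermediate
14 | nicotinoyl chloride hydrochloride | Cl.O=C(Cl)c1cccnc1 | starting material
15 | 2,2,6-trimethyl-4H-1,3-dioxin-4-one | CC1=CC(=O)OC(C)(C)O1 | starting material
16 | 2,2-dimethyl-6-[2-oxo-2-(pyridin-3-yl)ethyl]-4H-1,3-dioxin-4-one | O=C(CC1=CC(=O)OC(C)(C)O1)c1cccnc1 | intermediate
17 | 4-hydroxy-6-(pyridin-3-yl)-2H-pyran-2-one | O=c1cc(O)cc(-c2cccnc2)o1 | intermediate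
18 | 4-chloro-2-oxo-6-(pyridin-3-yl)-2H-pyran-3-carbaldehyde | O=Cc1c(Cl)cc(-c2cccnc2)oc1=O | intermediate
19 | potassium enolate of 13 (C1–O−, C1=C2) | C=C(C)[C@@H]1CC[C@]2(C)[C@H](C[C@H](B3OC(C)(C)C(C)(C)O3)C(C)=C2[O-])[C@@]12CCC(=O)OC2.[K+] | intermediate
20 | allylboronate aldehyde: C1 enol ether of 13 with the 4-oxygen of 3-formyl-6-(pyridin-3-yl)-2-pyranone | C=C(C)[C@@H]1CC[C@]2(C)[C@H](C[C@H](B3OC(C)(C)C(C)(C)O3)C(C)=C2Oc2cc(-c3cccnc3)oc(=O)c2C=O)[C@@]12CCC(=O)OC2 | intermediate
21 | pinacol borate ester of 22 (O–B on the carbinol oxygen) | C=C(C)[C@@H]1CC[C@]2(C)[C@H](CC=C(C)[C@@]23Oc2cc(-c4cccnc4)oc(=O)c2[C@@H]3OB2OC(C)(C)C(C)(C)O2)[C@@]12CCC(=O)OC2 | intermediate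
22 | target CNP0126103.3: decalin C1 is C2 of a 3-hydroxy-6-(pyridin-3-yl)-2,3-dihydro-4H-furo[3,2-c]pyran-4-one, C5 is the spiro carbon of the δ-lactone; furan O cis to 8a-CH3, 3-OH cis to decalin C2 | C=C(C)[C@@H]1CC[C@]2(C)[C@H](CC=C(C)[C@@]23Oc2cc(-c4cccnc4)oc(=O)c2[C@@H]3O)[C@@]12CCC(=O)OC2 | target

**Step count and risks**
Total step count: 10. Longest linear sequence: 8 steps (steps 1 to 7 and 10, from 1); the pyranone branch (steps 8 and 9) has 2 steps.

Step 4 may fail because a tertiary enolate must be alkylated by an unactivated homoallylic bromide (competing elimination of the bromide and O-alkylation). Fallback: from 6, alkylate with allyl bromide (LiN(iPr)2, THF) to the allyl ketone F1, hydroborate the terminal alkene chemoselectively (pinacolborane, RhCl(PPh3)3 cat.; then NaBO3) to the primary alcohol F2, oxidise with Dess–Martin periodinane/pyridine to the aldehyde F3, and olefinate with isopropylidenetriphenylphosphorane to come back to the route at 8.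

Step 5, the proposed new step, may fail through dark hydrolysis of the ketene-acetal adduct, hydration instead of desaturation at the tertiary carbon, or poor control at the lactone spiro carbon. Fallback with known chemistry: from 8, hydrolyse with PPTS in wet acetone to the acyclic formyl ester F4, convert it with TBSOTf/Et3N into the silyl enol ether F5, and cyclise with stoichiometric Cu(OTf)2/Cu2O in MeCN (oxidative cyclisation of unsaturated silyl enol ethers, in which divalent copper oxidises the tertiary radical to the less substituted alkene), coming back to the route at 10.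

Step 10 may fail because the enolate oxygen can bind the neighbouring boron, because C-attack or aldol addition at the aldehyde can compete with O-hetarylation, and because the allylboration must build a fully substituted carbon. Fallback: from 12, add dimethylsulfonium methylide (Me3S+ I−, KN(SiMe3)2) to the ketone anti to the angular methyl to give the spiro vinyl epoxide F6, open it at the tertiary allylic carbon with 17 as O–H pronucleophile under Pd2(dba)3/PPh3/Et3B (double inversion, net retention) to the tertiary pyranonyl ether alcohol F7, oxidise with Dess–Martin periodinane to the aldehyde F8, and close the dihydrofuran by Sc(OTf)3-catalysed intramolecular hydroxyalkylation at C3 of the 4-alkoxy-2-pyranone, coming back to the route at 22 (13 and 18 are then not needed).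

**Further compounds**
F1 | step 4 | allyl ketone: 8 with prop-2-en-1-yl in place of the 4-methylpent-3-en-1-yl group | CC1=CC[C@@H]([C@@](C)(CC=C)C1=O)C1=COC(OCC)(OCC)CC1
F2 | step 4 | primary alcohol: 6-(3-hydroxypropyl) analogue of 8 | CC1=CC[C@@H]([C@@](C)(CCCO)C1=O)C1=COC(OCC)(OCC)CC1
F3 | step 4 | aldehyde: 6-(3-oxopropyl) analogue of 8 | CC1=CC[C@@H]([C@@](C)(CCC=O)C1=O)C1=COC(OCC)(OCC)CC1
F4 | step 5 | acyclic formyl ester: ethyl 4-formyl-4-[2,4-dimethyl-2-(4-methylpent-3-en-1-yl)-3-oxocyclohex-4-en-1-yl]butanoate, ring centres as in 8, epimers at the formyl-bearing carbon | CC1=CC[C@@H]([C@@](C)(CCC=C(C)C)C1=O)C(C=O)CCC(=O)OCC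
F5 | step 5 | tert-butyldimethylsilyl enol ether of F4 (E/Z mixture) | CC1=CC[C@@H]([C@@](C)(CCC=C(C)C)C1=O)C(=CO[Si](C)(C)C(C)(C)C)CCC(=O)OCC
F6 | step 10 | spiro vinyl epoxide: oxirane at C1 of 12, CH2 trans and O cis to 8a-CH3 | C=C(C)[C@@H]1CC[C@]2(C)[C@H](CC=C(C)[C@@]23OC3)[C@@]12CCC(=O)OC2
F7 | step 10 | tertiary pyranonyl ether alcohol: C1 bears CH2OH (trans to 8a-CH3) and the 4-oxygen of 6-(pyridin-3-yl)-2-pyranone | C=C(C)[C@@H]1CC[C@]2(C)[C@H](CC=C(C)[C@@]2(CO)Oc2cc(-c3cccnc3)oc(=O)c2)[C@@]12CCC(=O)OC2
F8 | step 10 | aldehyde: F7 with CH2OH oxidised to CHO | C=C(C)[C@@H]1CC[C@]2(C)[C@H](CC=C(C)[C@@]2(C=O)Oc2cc(-c3cccnc3)oc(=O)c2)[C@@]12CCC(=O)OC2
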